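The scavenger in this flask is what we watch, because we assume each target leaves one equivalent of something that the scavenger takes up, and that whatever escapes it can tie coupling partner as idle adduct. The readings show nothing of that binding, so this is our assumption.

in all of them: substrate 0.40 M; free catalyst 5 mol%
- alder: coupling partner 1 equiv; scavenger 0.30 equiv (fed, over 20 h); run made earlier
- maple: coupling partner 4 equiv; scavenger 0.30 equiv (fed, over 20 h); run made earlier
- flask: coupling partner 2.00 equiv; scavenger 0.300 equiv (fed, over 20 h); time 40 h

- alder (time / h: substrate / %, target / %): 1.50: 95.9, 0.5; 5.00: 93.5, 2.8; 10.0: 89.2, 7.3; 15.0: 85.5, 11.3; 20.0: 81.2, 15.4; 25.0: 77.4, 19.3; 30.0: 74.0, 22.4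
- maple (time / h: substrate / %, target / %): 2.50: 93.9, 2.1; 4.00: 91.0, 4.4; 6.00: 88.4, 7.5; 10.0: 82.7, 13.9; 15.0: 75.8, 20.6; 20.0: 68.9, 28.0; 30.0: 55.3, 40.7

(readings scatter by 0.3 percentage points)

* part of the substrate that has reacted at 40 h
* share of the unused coupling partner that is free and not bound as idle adduct, at 40 h

- the numbers in the tables scatter with a standard deviation of 0.3 percentage points
- the earlier runs do not show how much of coupling partner is bound; that part of a forecast is a guess

We first need the slope of the target curve, as a fraction of the charged substrate per hour. Between 10.0 h and 30.0 h, alder and maple give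

alder: 0.00755 h⁻¹
maple: 0.0134 h⁻¹

The flask's 2.00 equiv is the geometric mean of 1 equiv and 4 equiv, so a power law in partner puts its slope s at the geometric mean of the two:

s = 0.0101 h⁻¹

The scavenger feed runs at 0.0150 h⁻¹, faster than s, so a stock of scavenger builds until the feed ends at 20 h. That is the first knee. On this reckoning the stock then falls at s, and target overtakes the scavenger charge at

29.8 h

Beyond that crossing, the target made in excess of the scavenger charge climbs at s, and by 40 h it stands at

S = 0.0409 M

We call S the surplus, the shortfall of the scavenger against the target made. If one partner goes per target, unused partner is 0.639 M. With the whole surplus bound, we estimate a floor for the free share of 93.6%. Adding the early gap between the charge and substrate plus target, 3.80%, our conversion is 44.0%.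

The forecast says 47% reacted, higher than our figure, and 88% free, lower than our floor, adding “Binding is probably partial”.

The flask gives 45.4% reacted and 97.6% free.

    substrate + free catalyst ⇌ catalyst intermediate A (K = 4.60 M⁻¹, k = 6.60 M⁻¹ h⁻¹)
    coupling partner + catalyst intermediate A ⇌ catalyst intermediate B (K = 1.30 M⁻¹, k = 2.40 M⁻¹ h⁻¹)
    catalyst intermediate B → released group + catalyst intermediate C (k = 2.10 h⁻¹)
    catalyst intermediate C ⇌ catalyst intermediate D (K = 0.120, k = 11.0 h⁻¹)
    catalyst intermediate D → free catalyst + target (k = 5.90 h⁻¹)
    coupling partner + released group ⇌ idle adduct, settled at all times (K = 0.550 M⁻¹)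
    scavenger + released group → scavenged by-product (k = 4.90 M⁻¹ h⁻¹)

At 40.0 h this flask holds 0.0147 M of idle adduct, less than our surplus, beside 0.0438 M of unpaired released group; the pairing constant times free partner is 0.335, and the adduct stands at that fraction of the unpaired released group. The neighbour flask, the same recipe with 0.68 M of substrate, makes 55.3% target by 40.0 h, so its surplus is 0.172 M and its estimated floor 82.5%, and it holds 0.0617 M of idle adduct at a free share of 93.6%.

The numbers in the tables are calculated for substances that don't exist.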